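**Retrosynthetic overview**
1. Talarophilone 23 ⇐ 21: the 2-oxopentyl chain is carried as a pent-1-ynyl group (gold hydration at the end) and O5 as a TIPS ether.
2. The orsellinate ring is built last, on the hindered ester: but-2-ynoate 16 + Chan's diene 18 (Diels–Alder/aromatisation).
3. The cyclohexenone, the quaternary C6 and the tertiary ester come from one event: α-ketol ring expansion of 1-acetylcyclopentenol silyl ether 12 (1,2-shift of the CH–OTIPS carbon from the carbinol carbon to the acetyl carbon), terminated by acyl fluoride 14.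
4. 12 ⇐ 1-ethoxyvinyllithium + (S)-5-silyloxycyclopentenone 7 ⇐ Davis α′-hydroxylation of 4 ⇐ triflation/Sonogashira of 1 with 2.
5. Ring order: cyclopentene (present in 1) → cyclohexenone (ring expansion) → arene ([4+2]).

Assumption: (+)-(2R,8aS)-(camphorsulfonyl)oxaziridine is taken as the antipode that gives the 5S alcohol in step 2; if the sense is opposite, its enantiomer is used under the same conditions.

**Step 1**
Reactants: 1 2-methylcyclopentane-1,3-dione; 2 pent-1-yne
Product: 4 2-methyl-3-(pent-1-yn-1-yl)cyclopent-2-en-1-one, via enol triflate 3 (not isolated)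
Conditions: Tf2O, Et3N, CH2Cl2, −78 → 0 °C; then 2, PdCl2(PPh3)2 (3 mol %), CuI (5 mol %), Et3N, THF, 25 °C
Reagents that add atoms: none
Why: The enolised 1,3-dione is O-triflated and the vinylogous acyl triflate undergoes Sonogashira coupling in the same flask, installing the masked side chain; no stereocentre is formed.

**Step 2**
Reactants: 4 2-methyl-3-(pent-1-yn-1-yl)cyclopent-2-en-1-one
Product: 7 (5S)-2-methyl-3-(pent-1-yn-1-yl)-5-[(triisopropylsilyl)oxy]cyclopent-2-en-1-one, via sodium dienolate 5 (not isolated), via sodium alkoxide 6 (not isolated)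
Conditions: NaHMDS, THF, −78 °C; (+)-(camphorsulfonyl)oxaziridine, −78 °C; TIPSOTf, −78 → 0 °C
Reagents that add atoms: (+)-(2R,8aS)-(camphorsulfonyl)oxaziridine, CC1(C)[C@@H]2CC[C@]13CS(=O)(=O)N4O[C@@]34C2; triisopropylsilyl triflate, CC(C)[Si](C(C)C)(C(C)C)OS(=O)(=O)C(F)(F)F
Why: NaHMDS removes the kinetic α′-proton to give the cross-conjugated dienolate, Davis oxaziridine enolate hydroxylation delivers oxygen to one enolate face under reagent control (sets C5 as S), and silylation in the flask blocks racemisation of the α-hydroxy ketone; TIPS is chosen because it does not migrate in step 4.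

**Step 3**
Reactants: 7 (5S)-2-methyl-3-(pent-1-yn-1-yl)-5-[(triisopropylsilyl)oxy]cyclopent-2-en-1-one; 8 ethyl vinyl ether
Product: 12 1-[(1R,5S)-2-methyl-3-(pent-1-yn-1-yl)-5-[(triisopropylsilyl)oxy]-1-[(trimethylsilyl)oxy]cyclopent-2-en-1-yl]ethan-1-one, via 1-ethoxyvinyllithium 9 (not isolated), via lithium alkoxide adduct 10 (not isolated), via silylated enol ether 11 (not isolated)
Conditions: 8, t-BuLi, THF, −78 → 0 °C; 7, −78 °C; TMSCl, −78 → 0 °C; then pH 3 citrate buffer, THF, 0 °C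
Reagents that add atoms: chlorotrimethylsilane, C[Si](C)(C)Cl; water, O
Why: The acyl-anion equivalent 1-ethoxyvinyllithium adds 1,2 to the enone carbonyl on the face anti to the neighbouring OTIPS group (sets C1 as R, new carbon substituent trans to OTIPS), TMSCl caps the tertiary alkoxide, and the α-alkoxy enol ether hydrolyses at pH 3 far faster than the tertiary TMS ether or the TIPS ether.

**Step 4**
Reactants: 12 1-[(1R,5S)-2-methyl-3-(pent-1-yn-1-yl)-5-[(triisopropylsilyl)oxy]-1-[(trimethylsilyl)oxy]cyclopent-2-en-1-yl]ethan-1-one; 13 but-2-ynoic acid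
Product: 16 (1R,6S)-1,3-dimethyl-2-oxo-4-(pent-1-yn-1-yl)-6-[(triisopropylsilyl)oxy]cyclohex-3-en-1-yl but-2-ynoate, via but-2-ynoyl fluoride 14 (not isolated), via ring-enlarged trimethylsilyl ether 15 (not isolated)
Conditions: 13, cyanuric fluoride, pyridine, CH2Cl2, 0 °C, cold-water wash (solution of 14); 12, TASF (10 mol %), THF, 0 → 25 °C, sealed; then 14, −40 → 0 °C
Reagents that add atoms: none
Why: Proposed new method: a fluoride-initiated, silyl-shuttled anionic α-ketol ring expansion terminated by an acyl fluoride – catalytic fluoride removes TMS from 12 to give a metal-free tertiary alkoxide whose C5–C1 bond shifts to the acetyl carbon (α-ketol/acyloin rearrangement, cyclopentene → cyclohexenone), and the new alkoxide takes TMS from the next molecule of 12 (or from Me3SiF), so 12 equilibrates catalytically to 15; 15 is the thermodynamic sink because only C5 migration gives the conjugated ynenone (the alkenyl-shift isomer is unconjugated and reverts) and because the 6R epimer can place both silyloxy groups trans-diaxial; with no chelating cation the C=O and C–O⁻ dipoles are anti and the acetyl methyl avoids the C2 methyl, so C5 (migrating with retention) bonds to the acetyl face that puts O6 trans to O5 (sets C6 as R); 14 then acylates the alkoxide and each acylation releases fluoride that desilylates the next molecule of 15, so the hindered tertiary ester forms without stoichiometric base (no dienolate acylation); closest known reactions are the base-mediated α-ketol ring expansion (steroid D-homoannulation type) and the fluoride-catalysed esterification of silyl ethers with acyl fluorides.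

**Step 5**
Reactants: 17 methyl acetoacetate
Product: 18 1-methoxy-1,3-bis[(trimethylsilyl)oxy]buta-1,3-diene (Chan's diene)
Conditions: TMSOTf (2.2 equiv), Et3N, Et2O, 0 → 25 °C
Reagents that add atoms: trimethylsilyl triflate, C[Si](C)(C)OS(=O)(=O)C(F)(F)F
Why: Double soft enolisation and O-silylation of the β-keto ester with TMSOTf/Et3N gives the 1,3-bis(silyl enol ether); no stereocentre is involved.

**Step 6**
Reactants: 16 (1R,6S)-1,3-dimethyl-2-oxo-4-(pent-1-yn-1-yl)-6-[(triisopropylsilyl)oxy]cyclohex-3-en-1-yl but-2-ynoate; 18 1-methoxy-1,3-bis[(trimethylsilyl)oxy]buta-1,3-diene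
Product: 21 (1R,6S)-1,3-dimethyl-2-oxo-4-(pent-1-yn-1-yl)-6-[(triisopropylsilyl)oxy]cyclohex-3-en-1-yl 2,4-dihydroxy-6-methylbenzoate, via Diels–Alder cycloadduct 19 (not isolated), via bis(trimethylsilyl) aryl ether 20 (not isolated)
Conditions: 18 (3 equiv), PhMe, 110 °C, sealed tube; then 1 M HCl, THF, 0 °C
Reagents that add atoms: none
Why: Diels–Alder reaction of the electron-rich diene with the ester-activated alkyne (diene CH2 terminus to the methyl-bearing β-carbon, ketene-acetal carbon to the α-carbon), then loss of methanol and acid desilylation, gives the 2,4-dihydroxy-6-methylbenzoate regiospecifically (resorcylate synthesis from alkynoates); the ynoate is the better dienophile than the internal ynenone and the ring stereocentres are untouched.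

**Step 7**
Reactants: 21 (1R,6S)-1,3-dimethyl-2-oxo-4-(pent-1-yn-1-yl)-6-[(triisopropylsilyl)oxy]cyclohex-3-en-1-yl 2,4-dihydroxy-6-methylbenzoate
Product: 23 talarophilone, via silyl-protected diketone 22 (not isolated)
Conditions: (JohnPhos)Au(MeCN)SbF6 (5 mol %), H2O (10 equiv), 1,4-dioxane, 60 °C; then HF·pyridine, THF, 0 → 25 °C
Reagents that add atoms: water, O
Why: Gold(I)-catalysed alkyne hydration puts water on the alkyne carbon remote from the enone (the carbon that carries positive charge in the conjugated system, as in ynone → 1,3-diketone hydrations) to give the 2-oxopentyl chain, and HF·pyridine then cleaves the TIPS ether under acidic conditions in which the hindered ester does not migrate and C5/C6 cannot epimerise (no hydrogen on C6, no base for retro-aldol).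

**Compound list**
1 | 2-methylcyclopentane-1,3-dione | CC1C(=O)CCC1=O | starting material
2 | pent-1-yne | CCCC#C | starting material
3 | 2-methyl-3-oxocyclopent-1-en-1-yl trifluoromethanesulfonate | CC1=C(OS(=O)(=O)C(F)(F)F)CCC1=O | intermediate
4 | 2-methyl-3-(pent-1-yn-1-yl)cyclopent-2-en-1-one | CCCC#CC1=C(C)C(=O)CC1 | intermediate
5 | sodium 5-methyl-4-(pent-1-yn-1-yl)cyclopenta-1,4-dien-1-olate | CCCC#CC1=C(C)C([O-])=CC1.[Na+] | intermediate
6 | sodium (1S)-3-methyl-2-oxo-4-(pent-1-yn-1-yl)cyclopent-3-en-1-olate | CCCC#CC1=C(C)C(=O)[C@@H]([O-])C1.[Na+] | intermediate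
7 | (5S)-2-methyl-3-(pent-1-yn-1-yl)-5-[(triisopropylsilyl)oxy]cyclopent-2-en-1-one | CCCC#CC1=C(C)C(=O)[C@@H](O[Si](C(C)C)(C(C)C)C(C)C)C1 | intermediate
8 | ethyl vinyl ether | C=COCC | starting material
9 | 1-ethoxyvinyllithium | [Li]C(=C)OCC | intermediate
10 | lithium (1R,5S)-1-(1-ethoxyethenyl)-2-methyl-3-(pent-1-yn-1-yl)-5-[(triisopropylsilyl)oxy]cyclopent-2-en-1-olate | CCCC#CC1=C(C)[C@]([O-])(C(=C)OCC)[C@@H](O[Si](C(C)C)(C(C)C)C(C)C)C1.[Li+] | intermediate
11 | (1R,5S)-1-(1-ethoxyethenyl)-2-methyl-3-(pent-1-yn-1-yl)-5-[(triisopropylsilyl)oxy]-1-[(trimethylsilyl)oxy]cyclopent-2-ene | CCCC#CC1=C(C)[C@](O[Si](C)(C)C)(C(=C)OCC)[C@@H](O[Si](C(C)C)(C(C)C)C(C)C)C1 | intermediate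
12 | 1-[(1R,5S)-2-methyl-3-(pent-1-yn-1-yl)-5-[(triisopropylsilyl)oxy]-1-[(trimethylsilyl)oxy]cyclopent-2-en-1-yl]ethan-1-one (acetyl trans to OTIPS) | CCCC#CC1=C(C)[C@](O[Si](C)(C)C)(C(C)=O)[C@@H](O[Si](C(C)C)(C(C)C)C(C)C)C1 | intermediate
13 | but-2-ynoic acid | CC#CC(O)=O | starting material
14 | but-2-ynoyl fluoride | CC#CC(F)=O | intermediate
15 | (5S,6R)-2,6-dimethyl-3-(pent-1-yn-1-yl)-5-[(triisopropylsilyl)oxy]-6-[(trimethylsilyl)oxy]cyclohex-2-en-1-one | CCCC#CC1=C(C)C(=O)[C@](C)(O[Si](C)(C)C)[C@@H](O[Si](C(C)C)(C(C)C)C(C)C)C1 | intermediate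
16 | (1R,6S)-1,3-dimethyl-2-oxo-4-(pent-1-yn-1-yl)-6-[(triisopropylsilyl)oxy]cyclohex-3-en-1-yl but-2-ynoate | CCCC#CC1=C(C)C(=O)[C@](C)(OC(=O)C#CC)[C@@H](O[Si](C(C)C)(C(C)C)C(C)C)C1 | intermediate
17 | methyl acetoacetate | COC(=O)CC(C)=O | starting material
18 | 1-methoxy-1,3-bis[(trimethylsilyl)oxy]buta-1,3-diene | COC(O[Si](C)(C)C)=CC(=C)O[Si](C)(C)C | intermediate
19 | (1R,6S)-1,3-dimethyl-2-oxo-4-(pent-1-yn-1-yl)-6-[(triisopropylsilyl)oxy]cyclohex-3-en-1-yl 6-methoxy-2-methyl-4,6-bis[(trimethylsilyl)oxy]cyclohexa-1,4-diene-1-carboxylate (both epimers at the ketal carbon) | CCCC#CC1=C(C)C(=O)[C@](C)(OC(=O)C2=C(C)CC(O[Si](C)(C)C)=CC2(OC)O[Si](C)(C)C)[C@@H](O[Si](C(C)C)(C(C)C)C(C)C)C1 | intermediate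
20 | (1R,6S)-1,3-dimethyl-2-oxo-4-(pent-1-yn-1-yl)-6-[(triisopropylsilyl)oxy]cyclohex-3-en-1-yl 2-methyl-4,6-bis[(trimethylsilyl)oxy]benzoate | CCCC#CC1=C(C)C(=O)[C@](C)(OC(=O)c2c(C)cc(O[Si](C)(C)C)cc2O[Si](C)(C)C)[C@@H](O[Si](C(C)C)(C(C)C)C(C)C)C1 | intermediate
21 | (1R,6S)-1,3-dimethyl-2-oxo-4-(pent-1-yn-1-yl)-6-[(triisopropylsilyl)oxy]cyclohex-3-en-1-yl 2,4-dihydroxy-6-methylbenzoate | CCCC#CC1=C(C)C(=O)[C@](C)(OC(=O)c2c(C)cc(O)cc2O)[C@@H](O[Si](C(C)C)(C(C)C)C(C)C)C1 | intermediate
22 | (1R,6S)-1,3-dimethyl-2-oxo-4-(2-oxopentyl)-6-[(triisopropylsilyl)oxy]cyclohex-3-en-1-yl 2,4-dihydroxy-6-methylbenzoate | CCCC(=O)CC1=C(C)C(=O)[C@](C)(OC(=O)c2c(C)cc(O)cc2O)[C@@H](O[Si](C(C)C)(C(C)C)C(C)C)C1 | intermediate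
23 | talarophilone, (1R,6S)-6-hydroxy-1,3-dimethyl-2-oxo-4-(2-oxopentyl)cyclohex-3-en-1-yl 2,4-dihydroxy-6-methylbenzoate (ester O and OH trans) | CCCC(=O)CC1=C(C)C(=O)[C@](C)(OC(=O)c2c(C)cc(O)cc2O)[C@@H](O)C1 | target

**Total step count:** 7. **Longest linear sequence:** 6 (steps 1, 2, 3, 4, 6, 7); step 5 is a one-step branch.

**Steps most likely to fail**

Step 4 (the new reaction). The risks are incomplete isomerisation, competing alkenyl (C2) migration, the C6 epimer, and acylation before rearrangement. The fallback uses known chemistry, sets out from 12 and comes back at 16. KOH in MeOH at 25–45 °C removes the TMS group and effects the classical hydroxide-mediated, non-chelated, equilibrating α-ketol ring expansion. The tertiary alcohol (5S,6R)-6-hydroxy-2,6-dimethyl-3-(pent-1-yn-1-yl)-5-[(triisopropylsilyl)oxy]cyclohex-2-en-1-one F1 is isolated, and any C6 epimer is removed by chromatography here. Oxalyl chloride converts 13 into but-2-ynoyl chloride F2. O-Lithiation of the alcohol with LiHMDS at −78 °C and immediate acylation with the chloride gives 16.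

Step 6. The β-methyl ynoate of a hindered tertiary ester may add the diene slowly, and the ynenone may compete. The fallback brings in a preformed arene, sets out from 12 (through the alcohol F1 above) and from 17, and comes back at 21. Self-condensation of 17 (NaH then n-BuLi, THF, reflux) gives methyl 2,4-dihydroxy-6-methylbenzoate F3. Aqueous KOH at 25 °C gives 2,4-dihydroxy-6-methylbenzoic acid F4. Acetone/TFAA/TFA gives 7-hydroxy-2,2,5-trimethyl-4H-1,3-benzodioxin-4-one F5, and TIPSCl/imidazole gives 2,2,5-trimethyl-7-[(triisopropylsilyl)oxy]-4H-1,3-benzodioxin-4-one F6. The sodium alkoxide of the alcohol F1 (NaHMDS, THF, −78 → 25 °C) opens this dioxinone with loss of acetone to give (1R,6S)-1,3-dimethyl-2-oxo-4-(pent-1-yn-1-yl)-6-[(triisopropylsilyl)oxy]cyclohex-3-en-1-yl 2-hydroxy-6-methyl-4-[(triisopropylsilyl)oxy]benzoate F7. TBAF/AcOH at 0 °C then removes only the aryl silyl ether to give 21.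

Step 2. The enantiomeric excess of the enolate hydroxylation and the α′ versus γ enolisation are uncertain. The fallback sets out from 4 and comes back at 7. Mn(OAc)3 in benzene/AcOH at 80 °C (radical α′-acetoxylation) gives racemic 3-methyl-2-oxo-4-(pent-1-yn-1-yl)cyclopent-3-en-1-yl acetate F8. Lipase hydrolysis (Amano PS, pH 7 buffer/MTBE, about 50 % conversion) resolves it to (5S)-5-hydroxy-2-methyl-3-(pent-1-yn-1-yl)cyclopent-2-en-1-one F9. This is taken from the alcohol fraction, or, if the lipase prefers the R ester, from the recovered S acetate by non-selective esterase hydrolysis. TIPSOTf/2,6-lutidine then gives 7.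

**Further compounds**
F1 | step 4 | (5S,6R)-6-hydroxy-2,6-dimethyl-3-(pent-1-yn-1-yl)-5-[(triisopropylsilyl)oxy]cyclohex-2-en-1-one | CCCC#CC1=C(C)C(=O)[C@](C)(O)[C@@H](O[Si](C(C)C)(C(C)C)C(C)C)C1
F2 | step 4 | but-2-ynoyl chloride | CC#CC(Cl)=O
F3 | step 6 | methyl 2,4-dihydroxy-6-methylbenzoate | COC(=O)c1c(C)cc(O)cc1O
F4 | step 6 | 2,4-dihydroxy-6-methylbenzoic acid | Cc1cc(O)cc(O)c1C(O)=O
F5 | step 6 | 7-hydroxy-2,2,5-trimethyl-4H-1,3-benzodioxin-4-one | Cc1cc(O)cc2OC(C)(C)OC(=O)c12
F6 | step 6 | 2,2,5-trimethyl-7-[(triisopropylsilyl)oxy]-4H-1,3-benzodioxin-4-one | Cc1cc(O[Si](C(C)C)(C(C)C)C(C)C)cc2OC(C)(C)OC(=O)c12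
F7 | step 6 | (1R,6S)-1,3-dimethyl-2-oxo-4-(pent-1-yn-1-yl)-6-[(triisopropylsilyl)oxy]cyclohex-3-en-1-yl 2-hydroxy-6-methyl-4-[(triisopropylsilyl)oxy]benzoate | CCCC#CC1=C(C)C(=O)[C@](C)(OC(=O)c2c(C)cc(O[Si](C(C)C)(C(C)C)C(C)C)cc2O)[C@@H](O[Si](C(C)C)(C(C)C)C(C)C)C1
F8 | step 2 | 3-methyl-2-oxo-4-(pent-1-yn-1-yl)cyclopent-3-en-1-yl acetate (racemic) | CCCC#CC1=C(C)C(=O)C(OC(C)=O)C1
F9 | step 2 | (5S)-5-hydroxy-2-methyl-3-(pent-1-yn-1-yl)cyclopent-2-en-1-one | CCCC#CC1=C(C)C(=O)[C@@H](O)C1
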